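Compound numbers are those of the list after the steps. Chain carbons are C1 (acyloxy carbon on C4 of ring A) to C6 (methyl); ring A is the 2,4-disubstituted oxazole, ring B the 5-substituted one.

## Analysis of the target

The target is a bis-oxazole in which C2 of ring A carries a methylene bound to C5 of ring B, and C4 of ring A carries the chain C1–C6. The chain is oxygenated at C1 (14-methylpentadecanoate ester of a heteroaryl carbinol), C3, C4 and C5 (free hydroxyls); C2 is a methylene and C6 a methyl group. The four stereocentres are 1R, 3S, 4R, 5S: in the extended chain the C1 and C3 oxygens are syn, C3/C4 anti and C4/C5 syn. Sensitive points are the single ester next to a 1,3-related free hydroxyl (base-promoted acyl migration), the doubly activated methylene between the rings, and the C2–H of ring B (both attacked by strong bases). The heterocycles are easy; the difficulty is to set four stereocentres on six carbons and to make exactly one of four secondary oxygens an ester without a long protecting-group sequence. The strategy rests on the 1,5-relationship of the C1 and C5 oxygens. Both can be the one oxygen of a pyran ring built on C1–C5, so that O–C1 stays masked until the ring is opened and the ring relays configuration from C1 to C3 and C4.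

## Retrosynthetic reasoning

**23 to 22.** The last operation only frees the C3 and C4 hydroxyls from the dioxolane of 22. Keeping them tied until the end is what makes C1 the only acylated oxygen and keeps base away from a hydroxy ester that could migrate.

**22 to 21.** The C5 carbinol is taken back to methyl ketone 21 (C5–H bond). The forward reduction has to deliver hydride anti to the C4–O bond without chelation, which gives the 4,5-syn arrangement.

**21 to 18 and 19.** The ester C–O bond at C1 is cut; acid 19 supplies the acyl group. The alcohol partner is the cyclic hemiketal 18, whose ring oxygen is O–C1 and whose open-chain tautomer is hydroxy ketone 20. Acylation therefore opens the ring, places the acyl group on C1 and reveals the C5 ketone in one operation, with no other free hydroxyl present.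

**18 to 17 to 16.** The hemiketal hydroxyl is traced to benzyl ketal 17 and the dioxolane to the cis-diol 16. A benzyloxy group is chosen at the ketal carbon rather than a simple alkoxy group because it is removed by hydrogenolysis. An acid-labile ketal flanked by an oxygenated carbon would have to be hydrolysed in competition with the dioxolane.

**16 to 14.** The C4–O bond and the exocyclic ketal C5–O bond are cut together. Both arise from oxidation of the enol ether C4=C5 of 14 on the face of the C3 hydroxyl, through epoxide 15, which is opened at the ketal carbon. This sets C4 relative to C3 (3,4-anti in the chain, cis on the ring).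

**14 to 13 to 12.** The target needs the C3 oxygen trans to the C1 substituent on the pyran ring (1,3-syn in the chain). Hydride reduction of the ring ketone gives the cis alcohol 12, so one inversion at C3 through ester 13 is accepted.

**12 to 11.** The C3–H bond is cut; ketone 11 carries all six chain carbons, with C3 as carbonyl and C4=C5 as enol ether.

**11 to 6 and 9 (key disconnection).** C1–C2 and O–C5 are cut. Aldehyde 6 already holds both oxazoles and the C1 carbon; diene 9 supplies C2–C6. The forward reaction must set C1 by catalyst control, as 6 has no stereocentre, and close the pyranone.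

**6 to 5 to 3 to 1 and 2.** The formyl group comes from ester 5. Ring A is cut at O1–C2 and N3–C2: amide 3 from acid 1 and serine ester 2, cyclodehydration to 4, dehydrogenation to 5. This keeps organometallic oxazole chemistry out of the route.

**9 to 8 to 7.** The diene is the silyl dienol ether of vinylogous ester 8, made by O-methylation of 7.

## Alternatives that were turned down

Alternative 1: The bond between C1 and the future C4 of ring A is cut. The chain comes from 2-deoxy-L-fucose A1, used as its tribenzyl aldehyde A2, and methyl isocyanoacetate A3 supplies N3 and C4 of ring A. In the forward key step A2 and A3 combine under [Au(CNC6H11)2]BF4 A4, a monovalent gold salt, and a chiral ferrocenylbisphosphine with an aminoalkyl side arm to give trans-oxazoline A5, with C1 set by the catalyst.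
- For: C3, C4 and C5 are bought, not made. On this point the alternative is stronger than the chosen route, which has to create them.
- Against: the oxazoline of A5 is not ring A. Its C5 is chain C1 and its oxygen is O–C1, so it must be hydrolysed, N-acylated with 1, adjusted to the aldehyde oxidation level and cyclodehydrated. The intermediates are β-oxygenated α-acylamino carbonyl compounds, for which β-elimination of the C1 oxygen is the easiest reaction. The C4 stereocentre of A5 is created only to be destroyed.
- Against: A2 is an α-unbranched, β-benzyloxy aldehyde, the weaker substrate class for this aldol and prone to loss of benzyloxide with the amine side arm. Three benzyl ethers must later be removed next to a heteroaryl carbinyl ester, and C1–OH must be told apart from three other oxygens.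
- Comparison: the chosen route instead has ring A ready before any stereocentre exists, only two protecting groups, and O–C1 differentiated by construction.

Alternative 2: C2–C3 is cut. The dioxolane aldehyde A6, which holds C3–C6 with C4 and C5 from the chiral pool, and ketene A7, generated in the flask, combine under a silylated cinchona alkaloid and a Lewis acid co-catalyst. An ammonium enolate aldol–lactonisation gives β-lactone A8 with C3 set.
- For: catalyst control at C3 without any inversion and C4/C5 without a ketone reduction; on both points it is stronger than the chosen route. The lactone is an activated acyl group at C1, and a 1,3-syn reduction from C3–OH could later set C1.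
- Against: C1 arrives as a carboxyl carbon, whereas the target needs it as a carbinol carbon bonded to C4 of ring A. That bond then requires a 4-metallated oxazole, which is incompatible with the acidic inter-ring methylene and the C2–H of ring B, or a de novo construction of ring A on a ketone.
- Against: C3–OH becomes free before C1–OH exists, so extra protection is needed to acylate C1 alone. A6 is an epimerisable α-alkoxy aldehyde under amine catalysis.
- Comparison: the chosen route makes the C1–ring A bond trivially (it is in aldehyde 6), sets C1 in the same step that builds the skeleton, and never has C1 and C3 hydroxyls free together.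

Alternative 3: Ring A is cut at O1–C5 and N3–C4. The fully elaborated, orthogonally protected terminal alkyne A9, 2-(oxazol-5-yl)acetamide A10 and a quinoline N-oxide react under (Mor-DalPhos)AuNTf2 A11, a cationic monovalent gold catalyst. The α-oxo gold carbene is trapped by the amide oxygen and the ketone condenses with the amide nitrogen to give A12.
- For: it is the most convergent plan, and A12 has O–C1 as the only triethylsilyl ether. Its endgame is shorter and more orthogonal than the chosen one.
- Against: the key step makes no stereocentre and no chain C–C bond. All four stereocentres of A9 must be built separately, so the total length is greater.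
- Against: alkyne oxidation places a ketone directly beside the C1 silyloxy stereocentre. That α-silyloxy ketone must condense with nitrogen, and enolisation or enamide tautomerism there threatens C1, as does loss of silanol. A10 also brings a basic nitrogen and an acidic methylene to a carbene-generating medium.
- Comparison: the chosen route gets a ring, two skeletal bonds and the first stereocentre from one catalytic step, with ring A made beforehand by robust chemistry.

Key step: step 6

Remark 1: 2-(oxazol-5-yl)acetic acid (1) and 14-methylpentadecanoic acid (19) are taken as purchasable.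
Remark 2: (R)-BINOL is assumed to direct addition to the Re face of aldehyde 6 (R carbinol), as in Ti(OiPr)4/BINOL-catalysed additions to aryl aldehydes; if the sense proves opposite for this heteroaryl aldehyde, the mirror-image ligand is used with no other change.

## Route

Step 1
Reactants: 1 2-(oxazol-5-yl)acetic acid; 2 L-serine methyl ester hydrochloride
Product: 3 methyl N-[2-(oxazol-5-yl)acetyl]-L-serinate
Conditions: EDC·HCl, HOBt, N-methylmorpholine, CH2Cl2, 0 °C to rt
Reagents that add atoms: none
Why: Carbodiimide/HOBt amide coupling; the amine outcompetes the primary hydroxyl, and the stereocentre is of no consequence because it is flattened in step 2.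

Step 2
Reactants: 3 methyl N-[2-(oxazol-5-yl)acetyl]-L-serinate
Product: 5 methyl 2-(oxazol-5-ylmethyl)oxazole-4-carboxylate, via oxazoline ester 4 (not isolated)
Conditions: DAST, CH2Cl2, −78 °C; then BrCCl3, DBU, 0 °C to rt
Reagents that add atoms: none
Why: Cyclodehydration of the β-hydroxy amide (O-activation, 5-exo-tet attack of the amide oxygen) gives oxazoline 4; bromination at its C4, the most acidic position next to the ester, and loss of HBr aromatise it to ring A.

Step 3
Reactants: 5 methyl 2-(oxazol-5-ylmethyl)oxazole-4-carboxylate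
Product: 6 2-(oxazol-5-ylmethyl)oxazole-4-carbaldehyde
Conditions: i-Bu2AlH (DIBAL-H), CH2Cl2, −78 °C; MeOH quench, aqueous work-up
Reagents that add atoms: none
Why: Partial ester reduction; the tetrahedral O-aluminated hemiacetal, held by chelation to N3 of ring A, persists at −78 °C and releases the aldehyde only on work-up.

Step 4
Reactants: 7 acetylacetone
Product: 8 (E)-4-methoxypent-3-en-2-one
Conditions: HC(OMe)3, MeOH, TsOH (cat.), rt
Reagents that add atoms: trimethyl orthoformate, COC(OC)OC
Why: Acid-catalysed O-methylation of the β-diketone through its ketal; loss of methanol gives the conjugated (E)-vinylogous ester.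

Step 5
Reactants: 8 (E)-4-methoxypent-3-en-2-one
Product: 9 (E)-4-methoxy-2-(trimethylsilyloxy)penta-1,3-diene
Conditions: LiN(i-Pr)2 (LDA), THF, −78 °C; then TMSCl, −78 to 0 °C
Reagents that add atoms: chlorotrimethylsilane, C[Si](C)(C)Cl
Why: Kinetic deprotonation of the vinylogous ester at the methyl ketone carbon (cross-conjugated enolate) and O-silylation give the 1-alkoxy-3-silyloxy diene with the alkene geometry of 8 retained.

Step 6
Reactants: 6 2-(oxazol-5-ylmethyl)oxazole-4-carbaldehyde; 9 (E)-4-methoxy-2-(trimethylsilyloxy)penta-1,3-diene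
Product: 11 (R)-6-methyl-2-[2-(oxazol-5-ylmethyl)oxazol-4-yl]-2,3-dihydro-4H-pyran-4-one, via silyl aldol adduct 10 (not isolated)
Conditions: Ti(OiPr)4 (10 mol%), (R)-BINOL (20 mol%), 4 Å MS, Et2O, −20 °C; then CF3CO2H, CH2Cl2, 0 °C
Reagents that add atoms: none
Why: The chiral Lewis acid formed from Ti(OiPr)4 and (R)-BINOL binds the formyl oxygen of 6, and the silyl enol ether terminus (CH2) of 9 adds to the Re face in an open Mukaiyama-type transition state, forming C1–C2 and giving silyl aldol 10. Trifluoroacetic acid then removes the silyl group, and the C1 oxygen adds to C5, the β-carbon of the β-methoxy enone, in a 6-endo-trig conjugate addition; loss of methanol gives vinylogous ester 11. The closest known reaction type is the Ti(OiPr)4/BINOL-catalysed cyclocondensation of aldehydes with 1-alkoxy-3-silyloxy dienes, a stepwise aldol–cyclisation that is formally a hetero-Diels–Alder reaction. The only new stereocentre, C1, is set by the chiral Lewis acid alone, since 6 has none, and the cyclisation breaks no bond at C1. Regiochemistry is fixed by the polarisation of the diene: the silyloxy-bearing terminus is its only nucleophilic carbon and the methoxy-bearing carbon the only electrophilic one. The step needs enantiofacial selectivity and turnover in the presence of two weakly basic oxazole nitrogens. The aldehyde has no α-hydrogen, so enolisation and self-condensation are excluded, and a formyl group on an electron-poor azole carbon is a reactive acceptor.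

Step 7
Reactants: 11 (R)-6-methyl-2-[2-(oxazol-5-ylmethyl)oxazol-4-yl]-2,3-dihydro-4H-pyran-4-one
Product: 12 (2R,4R)-6-methyl-2-[2-(oxazol-5-ylmethyl)oxazol-4-yl]-3,4-dihydro-2H-pyran-4-ol
Conditions: NaBH4, CeCl3·7H2O, MeOH, −78 °C; cold NaHCO3 quench
Reagents that add atoms: none
Why: Luche 1,2-reduction; hydride attacks the carbonyl along the pseudoaxial trajectory of the half-chair with the C2 heteroaryl group pseudoequatorial, giving the pseudoequatorial alcohol cis to it, and the hard reagent avoids conjugate reduction.

Step 8
Reactants: 12 (2R,4R)-6-methyl-2-[2-(oxazol-5-ylmethyl)oxazol-4-yl]-3,4-dihydro-2H-pyran-4-ol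
Product: 13 (2R,4S)-6-methyl-2-[2-(oxazol-5-ylmethyl)oxazol-4-yl]-3,4-dihydro-2H-pyran-4-yl 4-nitrobenzoate
Conditions: 4-O2NC6H4CO2H, PPh3, DIAD, toluene, −20 °C to rt
Reagents that add atoms: 4-nitrobenzoic acid, OC(=O)c1ccc(cc1)[N+](=O)[O-]
Why: Mitsunobu reaction; the alkoxyphosphonium ion is displaced by the carboxylate with inversion, turning 2,4-cis into 2,4-trans (chain C3 now S). Attack at the methyl-bearing enol ether carbon anti to the leaving group followed by suprafacial [3,3] shift of the tertiary ketal ester would end at the same trans ester, which also has the favoured pseudoaxial allylic acyloxy group.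

Step 9
Reactants: 13 (2R,4S)-6-methyl-2-[2-(oxazol-5-ylmethyl)oxazol-4-yl]-3,4-dihydro-2H-pyran-4-yl 4-nitrobenzoate
Product: 14 (2R,4S)-6-methyl-2-[2-(oxazol-5-ylmethyl)oxazol-4-yl]-3,4-dihydro-2H-pyran-4-ol
Conditions: K2CO3 (cat.), MeOH, 0 °C
Reagents that add atoms: none
Why: Base-catalysed transesterification of the electron-poor benzoate; acyl–oxygen cleavage leaves the C3 configuration untouched, and the enol ether and both oxazoles are inert to mild base.

Step 10
Reactants: 14 (2R,4S)-6-methyl-2-[2-(oxazol-5-ylmethyl)oxazol-4-yl]-3,4-dihydro-2H-pyran-4-ol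
Product: 16 (3S,4S,6R)-2-(benzyloxy)-2-methyl-6-[2-(oxazol-5-ylmethyl)oxazol-4-yl]tetrahydro-2H-pyran-3,4-diol, via anomeric epoxide 15 (not isolated)
Conditions: mCPBA, BnOH (10 equiv), CH2Cl2, −40 to 0 °C
Reagents that add atoms: 3-chloroperoxybenzoic acid, OOC(=O)c1cccc(Cl)c1; benzyl alcohol, OCc1ccccc1
Why: Hydroxyl-directed (Henbest-type) epoxidation; the peracid is hydrogen-bonded to the allylic hydroxyl and oxidises the electron-rich enol ether on that face, placing the chain C4 oxygen cis to the C3 hydroxyl on the ring. The tertiary anomeric epoxide 15 ionises to the oxocarbenium ion and is captured by benzyl alcohol at the ketal carbon, whose configuration is immaterial.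

Step 11
Reactants: 16 (3S,4S,6R)-2-(benzyloxy)-2-methyl-6-[2-(oxazol-5-ylmethyl)oxazol-4-yl]tetrahydro-2H-pyran-3,4-diol
Product: 17 (3aS,6R,7aS)-4-(benzyloxy)-2,2,4-trimethyl-6-[2-(oxazol-5-ylmethyl)oxazol-4-yl]tetrahydro-4H-[1,3]dioxolo[4,5-c]pyran
Conditions: 2-methoxypropene, PPTS (cat.), CH2Cl2, 0 °C
Reagents that add atoms: 2-methoxypropene, COC(C)=C
Why: Kinetic acetonide formation on the cis-vicinal diol; protonation of the enol ether reagent by the weak acid is far faster than ionisation of the ketoside, whose oxocarbenium ion is destabilised by the adjacent oxygenated carbon.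

Step 12
Reactants: 17 (3aS,6R,7aS)-4-(benzyloxy)-2,2,4-trimethyl-6-[2-(oxazol-5-ylmethyl)oxazol-4-yl]tetrahydro-4H-[1,3]dioxolo[4,5-c]pyran
Product: 18 (3aS,6R,7aS)-2,2,4-trimethyl-6-[2-(oxazol-5-ylmethyl)oxazol-4-yl]tetrahydro-4H-[1,3]dioxolo[4,5-c]pyran-4-ol
Conditions: H2 (1 atm), 10% Pd/C, EtOAc, rt
Reagents that add atoms: none
Why: Hydrogenolysis of the O-benzyl ketal frees the hemiketal without acid, so the acetonide is not at risk; the ring C1–O bond next to an electron-poor azole and the oxazoles themselves are not reduced under these mild conditions.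

Step 13
Reactants: 18 (3aS,6R,7aS)-2,2,4-trimethyl-6-[2-(oxazol-5-ylmethyl)oxazol-4-yl]tetrahydro-4H-[1,3]dioxolo[4,5-c]pyran-4-ol; 19 14-methylpentadecanoic acid
Product: 21 (1R)-2-[(4S,5S)-5-acetyl-2,2-dimethyl-1,3-dioxolan-4-yl]-1-[2-(oxazol-5-ylmethyl)oxazol-4-yl]ethyl 14-methylpentadecanoate, via open-chain hydroxy ketone 20 (not isolated)
Conditions: DCC, DMAP (cat.), CH2Cl2, 0 °C to rt
Reagents that add atoms: none
Why: Steglich esterification under Curtin–Hammett conditions; base-promoted ring–chain tautomerism supplies δ-hydroxy ketone 20, whose secondary C1 hydroxyl is acylated while the tertiary hemiketal hydroxyl of 18 is too hindered to compete. Acylation drains the equilibrium and unmasks the C5 ketone.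

Step 14
Reactants: 21 (1R)-2-[(4S,5S)-5-acetyl-2,2-dimethyl-1,3-dioxolan-4-yl]-1-[2-(oxazol-5-ylmethyl)oxazol-4-yl]ethyl 14-methylpentadecanoate
Product: 22 (1R)-2-[(4S,5R)-5-[(1S)-1-hydroxyethyl]-2,2-dimethyl-1,3-dioxolan-4-yl]-1-[2-(oxazol-5-ylmethyl)oxazol-4-yl]ethyl 14-methylpentadecanoate
Conditions: LiBH(s-Bu)3 (L-Selectride), THF, −78 °C; pH 7 buffer
Reagents that add atoms: none
Why: Felkin–Anh (polar) control; with the dioxolane C4–O bond anti to the incoming bulky, non-chelating hydride, attack past the C4 hydrogen gives the 4,5-syn alcohol (5S). The ester is inert to this reagent at −78 °C.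

Step 15
Reactants: 22 (1R)-2-[(4S,5R)-5-[(1S)-1-hydroxyethyl]-2,2-dimethyl-1,3-dioxolan-4-yl]-1-[2-(oxazol-5-ylmethyl)oxazol-4-yl]ethyl 14-methylpentadecanoate
Product: 23 (1R,3S,4R,5S)-3,4,5-trihydroxy-1-[2-(oxazol-5-ylmethyl)oxazol-4-yl]hexyl 14-methylpentadecanoate
Conditions: CF3CO2H/H2O/THF, 0 °C
Reagents that add atoms: none
Why: Acid-catalysed hydrolysis of the isopropylidene acetal; the acidic medium disfavours the base-promoted 1,3-acyl shift from O1 to O3, and the ester and both oxazoles tolerate brief cold aqueous acid.

## Compound list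

1 | 2-(oxazol-5-yl)acetic acid | OC(=O)Cc1cnco1 | starting material
2 | L-serine methyl ester hydrochloride | COC(=O)[C@@H](N)CO.Cl | starting material
3 | methyl N-[2-(oxazol-5-yl)acetyl]-L-serinate | COC(=O)[C@@H](NC(=O)Cc1cnco1)CO | intermediate
4 | methyl (S)-2-(oxazol-5-ylmethyl)-4,5-dihydrooxazole-4-carboxylate | COC(=O)[C@@H]1COC(Cc2cnco2)=N1 | intermediate
5 | methyl 2-(oxazol-5-ylmethyl)oxazole-4-carboxylate | COC(=O)c1coc(Cc2cnco2)n1 | intermediate
6 | 2-(oxazol-5-ylmethyl)oxazole-4-carbaldehyde | O=Cc1coc(Cc2cnco2)n1 | intermediate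
7 | acetylacetone (pentane-2,4-dione) | CC(=O)CC(C)=O | starting material
8 | (E)-4-methoxypent-3-en-2-one | CO/C(C)=C/C(C)=O | intermediate
9 | (E)-4-methoxy-2-(trimethylsilyloxy)penta-1,3-diene | CO/C(C)=C/C(=C)O[Si](C)(C)C | intermediate
10 | (R,E)-5-methoxy-1-[2-(oxazol-5-ylmethyl)oxazol-4-yl]-1-(trimethylsilyloxy)hex-4-en-3-one | CO/C(C)=C/C(=O)C[C@@H](O[Si](C)(C)C)c1coc(Cc2cnco2)n1 | intermediate
11 | (R)-6-methyl-2-[2-(oxazol-5-ylmethyl)oxazol-4-yl]-2,3-dihydro-4H-pyran-4-one | CC1=CC(=O)C[C@H](c2coc(Cc3cnco3)n2)O1 | intermediate
12 | (2R,4R)-6-methyl-2-[2-(oxazol-5-ylmethyl)oxazol-4-yl]-3,4-dihydro-2H-pyran-4-ol (2,4-cis) | CC1=C[C@H](O)C[C@H](c2coc(Cc3cnco3)n2)O1 | intermediate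
13 | (2R,4S)-6-methyl-2-[2-(oxazol-5-ylmethyl)oxazol-4-yl]-3,4-dihydro-2H-pyran-4-yl 4-nitrobenzoate (2,4-trans) | CC1=C[C@@H](OC(=O)c2ccc(cc2)[N+](=O)[O-])C[C@H](c2coc(Cc3cnco3)n2)O1 | intermediate
14 | (2R,4S)-6-methyl-2-[2-(oxazol-5-ylmethyl)oxazol-4-yl]-3,4-dihydro-2H-pyran-4-ol (2,4-trans) | CC1=C[C@@H](O)C[C@H](c2coc(Cc3cnco3)n2)O1 | intermediate
15 | (1S,3R,5S,6S)-1-methyl-3-[2-(oxazol-5-ylmethyl)oxazol-4-yl]-2,7-dioxabicyclo[4.1.0]heptan-5-ol (epoxide cis to the hydroxyl) | C[C@@]12O[C@H]2[C@@H](O)C[C@H](c2coc(Cc3cnco3)n2)O1 | intermediate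
16 | (3S,4S,6R)-2-(benzyloxy)-2-methyl-6-[2-(oxazol-5-ylmethyl)oxazol-4-yl]tetrahydro-2H-pyran-3,4-diol (ketal carbon not controlled, either configuration) | CC1(OCc2ccccc2)[C@@H](O)[C@@H](O)C[C@H](c2coc(Cc3cnco3)n2)O1 | intermediate
17 | (3aS,6R,7aS)-4-(benzyloxy)-2,2,4-trimethyl-6-[2-(oxazol-5-ylmethyl)oxazol-4-yl]tetrahydro-4H-[1,3]dioxolo[4,5-c]pyran (ketal carbon either configuration) | CC1(OCc2ccccc2)[C@H]2OC(C)(C)O[C@H]2C[C@H](c2coc(Cc3cnco3)n2)O1 | intermediate
18 | (3aS,6R,7aS)-2,2,4-trimethyl-6-[2-(oxazol-5-ylmethyl)oxazol-4-yl]tetrahydro-4H-[1,3]dioxolo[4,5-c]pyran-4-ol (equilibrating hemiketal) | CC1(O)[C@H]2OC(C)(C)O[C@H]2C[C@H](c2coc(Cc3cnco3)n2)O1 | intermediate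
19 | 14-methylpentadecanoic acid | CC(C)CCCCCCCCCCCCC(=O)O | starting material
20 | 1-[(4S,5S)-5-[(2R)-2-hydroxy-2-[2-(oxazol-5-ylmethyl)oxazol-4-yl]ethyl]-2,2-dimethyl-1,3-dioxolan-4-yl]ethan-1-one | CC(=O)[C@H]1OC(C)(C)O[C@H]1C[C@@H](O)c1coc(Cc2cnco2)n1 | intermediate
21 | (1R)-2-[(4S,5S)-5-acetyl-2,2-dimethyl-1,3-dioxolan-4-yl]-1-[2-(oxazol-5-ylmethyl)oxazol-4-yl]ethyl 14-methylpentadecanoate | CC(C)CCCCCCCCCCCCC(=O)O[C@H](C[C@@H]1OC(C)(C)O[C@@H]1C(C)=O)c1coc(Cc2cnco2)n1 | intermediate
22 | (1R)-2-[(4S,5R)-5-[(1S)-1-hydroxyethyl]-2,2-dimethyl-1,3-dioxolan-4-yl]-1-[2-(oxazol-5-ylmethyl)oxazol-4-yl]ethyl 14-methylpentadecanoate | CC(C)CCCCCCCCCCCCC(=O)O[C@H](C[C@@H]1OC(C)(C)O[C@@H]1[C@H](C)O)c1coc(Cc2cnco2)n1 | intermediate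
23 | (1R,3S,4R,5S)-3,4,5-trihydroxy-1-[2-(oxazol-5-ylmethyl)oxazol-4-yl]hexyl 14-methylpentadecanoate | CC(C)CCCCCCCCCCCCC(=O)O[C@H](C[C@H](O)[C@H](O)[C@H](C)O)c1coc(Cc2cnco2)n1 | target

## Step count and least certain steps

Total: 15 steps. Longest linear sequence: 13 steps (steps 1–3 and 6–15, from 1 and 2); the diene branch is steps 4–5.

**Step 6 (key step).** The most likely failure is slow turnover or poor enantiofacial selectivity. N3 of ring A sits next to the formyl group and can bind titanium together with the carbonyl oxygen, which changes the geometry the monodentate model relies on; the ring B nitrogen can also occupy the catalyst while a silyl-cation-catalysed background aldol runs unselectively. The fallback changes the control element from one-point to two-point binding. From 6 and 9, Cu(OTf)2 (divalent copper) with a C2-symmetric bis(oxazoline) ligand would hold N3 and the formyl oxygen in a five-membered chelate that exposes one aldehyde face to the silyl enol ether. The same aldol 10 would form and would be closed with CF3CO2H to return to 11. The fallback makes no compound outside the list, hence F0.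

**Step 8.** The activated allylic alcohol is also a vinylogous ketal precursor. Ionisation to the allyl oxocarbenium ion would allow loss of stereochemical integrity at C3, or elimination to a pyran diene, in competition with direct displacement. The fallback moves the inversion from C3 to C1, where an ordinary secondary carbinol is inverted during the esterification that has to be done anyway. From 6 and 9 with Ti(OiPr)4/(S)-BINOL, through the (S)-silyl aldol adduct F1, the (S)-dihydropyranone F2 would be obtained. Luche reduction would give the 2,4-cis pyranol F3, whose pseudoequatorial hydroxyl already has the target configuration at chain C3 and is the ideal directing group. mCPBA/BnOH would give, via the all-cis anomeric epoxide F4, the benzyl ketal diol F5; 2-methoxypropene/PPTS the benzyl ketal acetonide F6; and hydrogenolysis the C1-epimeric hemiketal F7. Its open-chain (1S)-hydroxy ketone tautomer F8 would be esterified with 19 under Mitsunobu conditions (PPh3, DIAD), which inverts C1 and returns to 21.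

**Step 10.** The directing hydroxyl of 14 is pseudoaxial in the favoured half-chair, a weaker geometry for peracid hydrogen bonding, so facial selectivity may be poor; acid-catalysed addition of benzyl alcohol to the enol ether without oxidation is a second diversion. The fallback replaces epoxidation by directed dihydroxylation. From 14, OsO4 (1 equiv) with TMEDA in CH2Cl2 at −78 °C adds on the face of the hydrogen-bonded allylic hydroxyl. Cleavage of the osmate ester would give the 2,3,4-triol hemiketal F9, and acid-catalysed ketalisation (BnOH, CSA) would return to 16.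

**Step 13.** The share of open-chain tautomer 20 may be small, so acylation may be slow, leaving time for O-acylation at the hemiketal oxygen or for base-induced epimerisation or β-elimination at C4 of keto ester 21. The fallback locks the open chain before acylation. From 18, 1,1-dimethylhydrazine would give the hydrazone alcohol F10; DCC/DMAP esterification with 19 the hydrazone ester F11; and mild two-phase hydrolysis (aqueous oxalic acid, Et2O) would return to 21.

**Step 14.** Facial selectivity may be insufficient if lithium chelation between the ketone and the dioxolane oxygen competes with the polar Felkin–Anh arrangement, because chelation leads to the 4,5-anti epimer. The fallback replaces substrate control by reagent control. From 21, Corey–Bakshi–Shibata reduction with the (R)-Me-CBS oxazaborolidine and BH3·SMe2 in THF at −30 °C, with the dioxolanyl group as the large substituent, would give 22. The fallback makes no compound outside the list, hence F0.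

## Further compounds

F0 | step 6 | none | none
F1 | step 8 | (S,E)-5-methoxy-1-[2-(oxazol-5-ylmethyl)oxazol-4-yl]-1-(trimethylsilyloxy)hex-4-en-3-one | CO/C(C)=C/C(=O)C[C@H](O[Si](C)(C)C)c1coc(Cc2cnco2)n1
F2 | step 8 | (S)-6-methyl-2-[2-(oxazol-5-ylmethyl)oxazol-4-yl]-2,3-dihydro-4H-pyran-4-one | CC1=CC(=O)C[C@@H](c2coc(Cc3cnco3)n2)O1
F3 | step 8 | (2S,4S)-6-methyl-2-[2-(oxazol-5-ylmethyl)oxazol-4-yl]-3,4-dihydro-2H-pyran-4-ol (2,4-cis) | CC1=C[C@@H](O)C[C@@H](c2coc(Cc3cnco3)n2)O1
F4 | step 8 | (1S,3S,5S,6S)-1-methyl-3-[2-(oxazol-5-ylmethyl)oxazol-4-yl]-2,7-dioxabicyclo[4.1.0]heptan-5-ol | C[C@@]12O[C@H]2[C@@H](O)C[C@@H](c2coc(Cc3cnco3)n2)O1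
F5 | step 8 | (3S,4S,6S)-2-(benzyloxy)-2-methyl-6-[2-(oxazol-5-ylmethyl)oxazol-4-yl]tetrahydro-2H-pyran-3,4-diol (ketal carbon either configuration) | CC1(OCc2ccccc2)[C@@H](O)[C@@H](O)C[C@@H](c2coc(Cc3cnco3)n2)O1
F6 | step 8 | (3aS,6S,7aS)-4-(benzyloxy)-2,2,4-trimethyl-6-[2-(oxazol-5-ylmethyl)oxazol-4-yl]tetrahydro-4H-[1,3]dioxolo[4,5-c]pyran (ketal carbon either configuration) | CC1(OCc2ccccc2)[C@H]2OC(C)(C)O[C@H]2C[C@@H](c2coc(Cc3cnco3)n2)O1
F7 | step 8 | (3aS,6S,7aS)-2,2,4-trimethyl-6-[2-(oxazol-5-ylmethyl)oxazol-4-yl]tetrahydro-4H-[1,3]dioxolo[4,5-c]pyran-4-ol (equilibrating hemiketal) | CC1(O)[C@H]2OC(C)(C)O[C@H]2C[C@@H](c2coc(Cc3cnco3)n2)O1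
F8 | step 8 | 1-[(4S,5S)-5-[(2S)-2-hydroxy-2-[2-(oxazol-5-ylmethyl)oxazol-4-yl]ethyl]-2,2-dimethyl-1,3-dioxolan-4-yl]ethan-1-one | CC(=O)[C@H]1OC(C)(C)O[C@H]1C[C@H](O)c1coc(Cc2cnco2)n1
F9 | step 10 | (3S,4S,6R)-2-methyl-6-[2-(oxazol-5-ylmethyl)oxazol-4-yl]tetrahydro-2H-pyran-2,3,4-triol (equilibrating hemiketal) | CC1(O)[C@@H](O)[C@@H](O)C[C@H](c2coc(Cc3cnco3)n2)O1
F10 | step 13 | (1R)-2-[(4S,5R)-5-[(E)-1-(2,2-dimethylhydrazinylidene)ethyl]-2,2-dimethyl-1,3-dioxolan-4-yl]-1-[2-(oxazol-5-ylmethyl)oxazol-4-yl]ethan-1-ol | CN(C)/N=C(\C)[C@H]1OC(C)(C)O[C@H]1C[C@@H](O)c1coc(Cc2cnco2)n1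
F11 | step 13 | (1R)-2-[(4S,5R)-5-[(E)-1-(2,2-dimethylhydrazinylidene)ethyl]-2,2-dimethyl-1,3-dioxolan-4-yl]-1-[2-(oxazol-5-ylmethyl)oxazol-4-yl]ethyl 14-methylpentadecanoate | CC(C)CCCCCCCCCCCCC(=O)O[C@H](C[C@@H]1OC(C)(C)O[C@@H]1/C(C)=N/N(C)C)c1coc(Cc2cnco2)n1
F0 | step 14 | none | none
A1 | alternative 1 | 2-deoxy-L-fucose (2,6-dideoxy-L-lyxo-hexose, open-chain form) | O=CC[C@H](O)[C@H](O)[C@H](C)O
A2 | alternative 1 | (3S,4R,5S)-3,4,5-tris(benzyloxy)hexanal | O=CC[C@H](OCc1ccccc1)[C@H](OCc1ccccc1)[C@H](C)OCc1ccccc1
A3 | alternative 1 | methyl isocyanoacetate | [C-]#[N+]CC(=O)OC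
A4 | alternative 1 | bis(cyclohexyl isocyanide)gold tetrafluoroborate, [Au(CNC6H11)2]BF4 | [C-]#[N+]C1CCCCC1.[C-]#[N+]C1CCCCC1.[Au+].F[B-](F)(F)F
A5 | alternative 1 | methyl (4S,5R)-5-[(2S,3R,4S)-2,3,4-tris(benzyloxy)pentyl]-4,5-dihydrooxazole-4-carboxylate | COC(=O)[C@H]1N=CO[C@@H]1C[C@H](OCc2ccccc2)[C@H](OCc2ccccc2)[C@H](C)OCc2ccccc2
A6 | alternative 2 | (4R,5S)-2,2,5-trimethyl-1,3-dioxolane-4-carbaldehyde | O=C[C@@H]1OC(C)(C)O[C@H]1C
A7 | alternative 2 | ketene | C=C=O
A8 | alternative 2 | (S)-4-[(4R,5S)-2,2,5-trimethyl-1,3-dioxolan-4-yl]oxetan-2-one | O=C1C[C@H](O1)[C@@H]2OC(C)(C)O[C@H]2C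
A9 | alternative 3 | terminal alkyne carrying the C1–C6 chain in the target configuration: C1 triethylsilyl ether, C3/C4 acetonide, C5 tert-butyldimethylsilyl ether | CC[Si](CC)(CC)O[C@H](C[C@@H]1OC(C)(C)O[C@@H]1[C@H](C)O[Si](C)(C)C(C)(C)C)C#C
A10 | alternative 3 | 2-(oxazol-5-yl)acetamide | NC(=O)Cc1cnco1
A11 | alternative 3 | (Mor-DalPhos)AuNTf2, [di(1-adamantyl)(2-morpholinophenyl)phosphine]gold bis(trifluoromethanesulfonyl)imide | C1COCCN1c1ccccc1P(C12CC3CC(CC(C3)C1)C2)C12CC3CC(CC(C3)C1)C2.[Au+].FC(F)(F)S(=O)(=O)[N-]S(=O)(=O)C(F)(F)F
A12 | alternative 3 | protected bis-oxazole in the target configuration: C1 triethylsilyl ether, C3/C4 acetonide, C5 tert-butyldimethylsilyl ether | CC[Si](CC)(CC)O[C@H](C[C@@H]1OC(C)(C)O[C@@H]1[C@H](C)O[Si](C)(C)C(C)(C)C)c2coc(Cc3cnco3)n2
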